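# Synthesis plan for CNP0179668.1 (compound 24)

Position numbers: tetrahydrofuran ring O1, C2–C5; dihydrobenzofuran ring O1′, C2′, C3′, C5′, C7′.

## The problem

Compound 24 joins two oxygen heterocycles through one aryl–carbon bond. One is a 2,3,4,5-tetrasubstituted tetrahydrofuran: C2 carries a 4-hydroxy-3-methoxybenzyl group, C3 a hydroxyl, C4 a hydroxymethyl group and C5 an aryl group, all four centres S. The other is a 7′-methoxy-2′-aryl-3′-hydroxymethyl-2,3-dihydrobenzofuran (2′R,3′R), whose C5′ is bonded to C5. The benzene ring between them insulates the two sets of stereocentres. Each half therefore needs its own source of absolute configuration, and the relative configuration of the halves is only as good as the enantiopurity of each.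

In the tetrahydrofuran the C2 benzyl group, the C3 hydroxyl and the C5 aryl group lie on one face and the C4 hydroxymethyl group on the other (2,3-cis, 3,4-trans, 4,5-trans). C4 and C5 can be set together in an aldol bond construction, the C5 oxygen can then direct C3 (1,3-anti), and the C3 hydroxyl can direct C2.

The dihydrobenzofuran is the cis isomer, the less stable one. It must be made under kinetic control and then kept from epimerising: acid can ionise the C2′–O1′ bond next to the para-oxygenated aryl ring, and base can open it through a quinone methide once the phenol is free. The C5–O1 bond is a benzylic ether of an electron-rich arene and is open to ionisation and hydrogenolysis in the same way. The two guaiacyl phenols are easily oxidised.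

The feature that makes the key step possible sits at C2. It bears an exocyclic CH2 bonded to an aryl ring and is flanked by O1 and the hydroxyl-bearing C3. Cutting O1–C2 and the CH2–aryl bond uncovers a terminal alkene whose allylic carbon is C3. The C5 hydroxyl can then close the ring onto the iodine-activated alkene while the free C3 hydroxyl decides which face reacts.

## Retrosynthesis

**Protecting groups (24 from 23 from 22).** The last operations only remove groups. The two phenols are released last and under neutral conditions, by hydrogenolysis of benzyl ethers (23 to 24), because a phenoxide para to C2′ could open the cis-dihydrobenzofuran. The C4 hydroxymethyl group travels as a benzyl ether and leaves in the same step. The C3′ hydroxymethyl group is carried as a tert-butyldiphenylsilyl ether (22 to 23). It has to be protected at the stage of hydroxy aldehyde 8, where silylation is harmless and a base-mediated benzylation is not. The C3 hydroxyl is never protected.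

**CH2–aryl bond (22 from 19 and 21).** The bond between the exocyclic CH2 on C2 and its aryl ring is cut, giving primary iodide 19 and aryl iodide 21.
- Carrying the aryl group on the alkene through the cyclisation is worse: an electron-rich styrene is attacked at the benzylic carbon and would close a six-membered ring.
- Palladium-catalysed carboetherification with an aryl halide would form O1–C2 and CH2–aryl together, but that reaction type favours 2,3-trans products.
- The forward coupling must join a C(sp3) and a C(sp2) centre without a long-lived alkylmetal, since O1 lies β to the iodide carbon and would be expelled. A nickel-catalysed reductive cross-electrophile coupling meets this and tolerates the free C3 hydroxyl.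

**O1–C2 bond (19 from 18), the key disconnection.** Cutting O1–C2 gives the acyclic 1,3-anti diol 18 with a terminal alkene. Cutting O1–C5 instead would mean closing the ring by displacement at the benzylic carbon, which would run through the stabilised cation and lose the C5 configuration. Diol 18 has three stereocentres, each within reach of acyclic stereocontrol. The forward reaction must close only through the benzylic hydroxyl, in the 5-exo mode, and place the iodomethyl group cis to the C3 hydroxyl.

**C3 carbinol and vinyl group (18 from 17 from 16 from 15).** The C3 carbinol is traced to enone 17, so that the C5 hydroxyl can deliver hydride and set the 1,3-anti relationship. The carbonyl–vinyl bond is cut to Weinreb amide 16, which comes from imide 15 by exchange of the auxiliary. Each precursor is one functional group simpler, and the reduction leaves the enone double bond alone.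

**Aldol bond (15 from 9 and 13).** The bond between the future C4 and C5 is cut to aldehyde 9 and the 3-(benzyloxy)propanoyl imide 13. An anti-selective auxiliary aldol sets both centres at once, and sets them from the auxiliary, not from the remote stereocentres of 9. This is what the insulated halves require. Imide 13 is one step from acid 10 and oxazolidinone 11.

**Aldehyde adjustments (9 from 8 from 7 from 6).** The aldehyde and the protected hydroxymethyl group are traced to the two ester groups of diester 6. Both are reduced together, and only the benzylic alcohol of diol 7 is oxidised back.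

**C2′–C3′ bond (6 from 5).** The dihydrobenzofuran is opened at C2′–C3′ to aryldiazoacetate 5. Carbene insertion into the benzylic ether C–H bond forms the cis isomer kinetically and sets both centres from a chiral catalyst. Closing O1′–C2′ by substitution needs an auxiliary aldol and extra protecting-group changes. Oxidative phenol coupling gives the trans isomer.

**Diazo ester (5 from 4 from 3 from 1 and 2).** Diazo transfer leads back to arylacetate 4. Its aryl–CH2 bond is cut to aryl bromide 3 and a two-carbon zinc ester enolate. The ether bond of 3 is cut to phenol 1 and benzylic alcohol 2. The ester of 1 already sits at the future C5′ and the bromine at the future C3a′.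

## Roads not taken

**Alternative 1:** Dichloroketene cycloaddition and ring expansion.
- Cut: the C3–C4 bond and the bond from C2 to the future C5, with O1 inserted later.
- Forward key step: dichloroketene A3 adds across the Z-enol ether A2, whose chiral 1-arylethyl group shields one face, to give cyclobutanone A1. The future C2 and C3 are cis because the addition is suprafacial on a Z-alkene.
- Merit: the 2,3-cis relationship is stereospecific, not merely selective, and the absolute configuration comes from a recoverable auxiliary. In this respect it is more secure than the chosen iodoetherification.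
- Weak points: after A1 the synthesis still needs dechlorination, oxidative ring expansion, a hydroxymethyl group at C4, the aryl group at C5 and reductive removal of the lactol oxygen. An enolate at C4 has the auxiliary alkoxide in the β position and can eliminate it. The C5 reduction and auxiliary removal need strong acid, which the cis-dihydrobenzofuran tolerates poorly.
- Comparison: the chosen plan sets C3, C4 and C5 in the open chain by well-understood reactions. Its ring closure runs in bicarbonate-buffered medium, and three steps remain after the key step.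

**Alternative 2:** Syn-aldol and invertive Mitsunobu closure of the dihydrobenzofuran.
- Cut: the O1′–C2′ bond.
- Forward key step: phenol A5 closes under triphenylphosphine and diisopropyl azodicarboxylate to give the cis-dihydrobenzofuran A4, with inversion at the benzylic carbon. The tosyloxy group on the aryl ring holds back ionisation.
- Merit: both dihydrobenzofuran centres come from an auxiliary aldol, so the enantiopurity of this half is more certain than with the catalytic C–H insertion chosen here.
- Weak points: the arylacetic acid partner must first be made. The tosylate has to be exchanged for a hydrogenolysable group, and the bromide of A4 converted to the aldehyde. The benzylic alcohol can still react partly by ionisation, which would give the trans isomer. The step also leaves the tetrahydrofuran, with its four stereocentres, unsolved.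
- Comparison: the chosen plan reaches cis ester 6 in four steps from 1, and the cis ring forms directly. The lower certainty in enantiopurity is met by possible enrichment at 7 or 8, and the key step is spent where the greater difficulty lies.

**Alternative 3:** Petasis–Ferrier rearrangement.
- Cut: the C4–C5 bond, with ring closure.
- Forward key step: Me2AlCl ionises the methylene dioxolane A7 to an aluminium enolate and an aryl oxocarbenium ion, which recombine to the 2,5-cis tetrahydrofuran-3-one A6.
- Merit: it is more convergent than the chosen plan. A carbon–carbon bond and the ring form together, and C2 comes from an aryllactic acid.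
- Weak points: A6 lacks the C4 hydroxymethyl group. Introducing it needs an enolate that can also form toward C2, which epimerises the benzyl centre, or can expel O1 from C5. The ketone must then be reduced from the face that the new C4 substituent shields, to put the hydroxyl cis to the C2 benzyl group. The Lewis acid meets the ionisable C2′–O1′ bond.
- Comparison: the chosen plan is more linear but fixes C3 and C4 before the ring closes and needs no enolate chemistry on the ring.

Key step: step 13

**Assumptions**
- Dirhodium tetrakis[N-phthaloyl-(S)-tert-leucinate], Rh2(S-PTTL)4, is taken to give the (2′R)-configured cis-dihydrobenzofuran from an ortho-benzyloxy aryldiazoacetate; if the sense is opposite, the (R)-tert-leucinate catalyst is used with no other change.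
- The MgCl2-catalysed anti-aldol of the (S)-4-benzyloxazolidinone imide is taken to attack the chelated enolate on the face away from the auxiliary benzyl group and give the (2R,3S) adduct; if not, the (R)-auxiliary is used.
- Compounds 1, 2, 10, 11 and 20 are taken to be catalogue chemicals.

**Abbreviations in names**
- ArSi = (2R,3R)-2-[4-(benzyloxy)-3-methoxyphenyl]-3-{[(tert-butyldiphenylsilyl)oxy]methyl}-7-methoxy-2,3-dihydro-1-benzofuran-5-yl (2,3-cis).
- ArOH = the same group with a free 3-(hydroxymethyl) substituent.

## Steps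

Step 1
Reactants: 1 methyl 3-bromo-4-hydroxy-5-methoxybenzoate; 2 [4-(benzyloxy)-3-methoxyphenyl]methanol
Product: 3 methyl 4-{[4-(benzyloxy)-3-methoxyphenyl]methoxy}-3-bromo-5-methoxybenzoate
Conditions: PPh3, DIAD, THF, 0 °C to rt
Reagents that add atoms: none
Why: Mitsunobu etherification; the phenol is made acidic by the para ester and ortho bromine and is a good pronucleophile, and the primary benzylic alcohol is activated without isolating a reactive benzylic halide.

Step 2
Reactants: 3 methyl 4-{[4-(benzyloxy)-3-methoxyphenyl]methoxy}-3-bromo-5-methoxybenzoate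
Product: 4 methyl 4-{[4-(benzyloxy)-3-methoxyphenyl]methoxy}-3-methoxy-5-(2-methoxy-2-oxoethyl)benzoate
Conditions: BrZnCH2CO2Me (from BrCH2CO2Me, Zn dust, cat. TMSCl, THF), Pd2(dba)3 (2.5 mol%), XPhos (10 mol%), THF, 60 °C
Reagents that add atoms: (2-methoxy-2-oxoethyl)zinc bromide, COC(=O)C[Zn]Br
Why: Palladium-catalysed α-arylation of a zinc ester enolate (Negishi-type coupling of a Reformatsky reagent); the zinc enolate does not attack the benzoate ester and gives the monoarylated acetate.

Step 3
Reactants: 4 methyl 4-{[4-(benzyloxy)-3-methoxyphenyl]methoxy}-3-methoxy-5-(2-methoxy-2-oxoethyl)benzoate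
Product: 5 methyl 4-{[4-(benzyloxy)-3-methoxyphenyl]methoxy}-3-(1-diazo-2-methoxy-2-oxoethyl)-5-methoxybenzoate
Conditions: p-ABSA, DBU, MeCN, 0 °C to rt
Reagents that add atoms: 4-acetamidobenzenesulfonyl azide (p-ABSA), CC(=O)Nc1ccc(cc1)S(=O)(=O)N=[N+]=[N-]
Why: Regitz diazo transfer to an arylacetate; the benzylic ester methylene is the only position acidic enough to react.

Step 4
Reactants: 5 methyl 4-{[4-(benzyloxy)-3-methoxyphenyl]methoxy}-3-(1-diazo-2-methoxy-2-oxoethyl)-5-methoxybenzoate
Product: 6 dimethyl (2R,3S)-2-[4-(benzyloxy)-3-methoxyphenyl]-7-methoxy-2,3-dihydro-1-benzofuran-3,5-dicarboxylate (2,3-cis)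
Conditions: Rh2(S-PTTL)4 (1–2 mol%), toluene, −60 °C
Reagents that add atoms: none
Why: Enantioselective intramolecular 1,5 C–H insertion of a dirhodium carbene into the ether methylene, which is activated by the oxygen and the electron-rich aryl ring; this catalyst class gives cis-2-aryl-2,3-dihydrobenzofuran-3-carboxylates kinetically, so both stereocentres are set by the catalyst, and the low temperature keeps the cis ester from epimerising.

Step 5
Reactants: 6 dimethyl (2R,3S)-2-[4-(benzyloxy)-3-methoxyphenyl]-7-methoxy-2,3-dihydro-1-benzofuran-3,5-dicarboxylate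
Product: 7 {(2R,3R)-2-[4-(benzyloxy)-3-methoxyphenyl]-7-methoxy-2,3-dihydro-1-benzofuran-3,5-diyl}dimethanol (2,3-cis)
Conditions: DIBAL-H (excess), CH2Cl2, −78 to 0 °C; Rochelle salt work-up
Reagents that add atoms: none
Why: Hydride reduction of both esters; DIBAL-H is not basic, so the epimerisable C3′ ester is reduced before it can equilibrate to the trans isomer, after which C3′ is no longer acidic.

Step 6
Reactants: 7 {(2R,3R)-2-[4-(benzyloxy)-3-methoxyphenyl]-7-methoxy-2,3-dihydro-1-benzofuran-3,5-diyl}dimethanol
Product: 8 (2R,3R)-2-[4-(benzyloxy)-3-methoxyphenyl]-3-(hydroxymethyl)-7-methoxy-2,3-dihydro-1-benzofuran-5-carbaldehyde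
Conditions: activated MnO2, CH2Cl2, rt
Reagents that add atoms: none
Why: Chemoselective MnO2 oxidation; only the benzylic alcohol is activated toward this oxidant, and the saturated primary alcohol on C3′ is left.

Step 7
Reactants: 8 (2R,3R)-2-[4-(benzyloxy)-3-methoxyphenyl]-3-(hydroxymethyl)-7-methoxy-2,3-dihydro-1-benzofuran-5-carbaldehyde
Product: 9 (2R,3R)-2-[4-(benzyloxy)-3-methoxyphenyl]-3-{[(tert-butyldiphenylsilyl)oxy]methyl}-7-methoxy-2,3-dihydro-1-benzofuran-5-carbaldehyde
Conditions: TBDPSCl, imidazole, DMF, rt
Reagents that add atoms: tert-butyl(chloro)diphenylsilane, CC(C)(C)[Si](Cl)(c1ccccc1)c1ccccc1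
Why: Silyl ether formation at the primary hydroxyl under conditions that do not touch the aldehyde; the group withstands the Lewis acids, the Grignard reagent and the acetic acid used later.

Step 8
Reactants: 10 3-(benzyloxy)propanoic acid; 11 (4S)-4-benzyl-1,3-oxazolidin-2-one
Product: 13 (4S)-4-benzyl-3-[3-(benzyloxy)propanoyl]-1,3-oxazolidin-2-one, via 3-(benzyloxy)propanoic pivalic anhydride 12 (not isolated)
Conditions: PivCl, Et3N, THF, −20 °C; then 11, LiCl, rt
Reagents that add atoms: none
Why: N-acylation of the oxazolidinone through a mixed pivalic anhydride with LiCl activation; no strong base is used, so benzyloxide is not eliminated from the β position.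

Step 9
Reactants: 9 (2R,3R)-2-[4-(benzyloxy)-3-methoxyphenyl]-3-{[(tert-butyldiphenylsilyl)oxy]methyl}-7-methoxy-2,3-dihydro-1-benzofuran-5-carbaldehyde; 13 (4S)-4-benzyl-3-[3-(benzyloxy)propanoyl]-1,3-oxazolidin-2-one
Product: 15 (4S)-4-benzyl-3-[(2R,3S)-2-[(benzyloxy)methyl]-3-hydroxy-3-(ArSi)propanoyl]-1,3-oxazolidin-2-one, via O-trimethylsilyl ether of the aldol adduct 14 (not isolated)
Conditions: MgCl2 (20 mol%), Et3N, TMSCl, EtOAc, rt; then aq citric acid, MeOH/THF, 0 °C
Reagents that add atoms: none
Why: Magnesium halide-catalysed anti-selective aldol of an N-acyloxazolidinone with a non-enolisable aromatic aldehyde; soft enolisation gives the chelated Z-enolate, the aldehyde adds to the face away from the auxiliary benzyl group, and silylation of the aldolate turns the catalyst over, setting the two new centres (2R,3S, the future C4 and C5) anti. Any minor enantiomer of 9 ends in a diastereomeric adduct that may be separable here.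

Step 10
Reactants: 15 (4S)-4-benzyl-3-[(2R,3S)-2-[(benzyloxy)methyl]-3-hydroxy-3-(ArSi)propanoyl]-1,3-oxazolidin-2-one
Product: 16 (2R,3S)-2-[(benzyloxy)methyl]-3-hydroxy-N-methoxy-N-methyl-3-(ArSi)propanamide
Conditions: MeNHOMe·HCl, AlMe3, CH2Cl2, −15 °C to rt
Reagents that add atoms: N,O-dimethylhydroxylamine hydrochloride, CNOC.Cl
Why: Aluminium amide transamidation of a β-hydroxy imide to the Weinreb amide; the aluminium alkoxide of the free hydroxyl directs attack to the exocyclic carbonyl, and auxiliary 11 is recovered.

Step 11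
Reactants: 16 (2R,3S)-2-[(benzyloxy)methyl]-3-hydroxy-N-methoxy-N-methyl-3-(ArSi)propanamide
Product: 17 (4R,5S)-4-[(benzyloxy)methyl]-5-hydroxy-5-(ArSi)pent-1-en-3-one
Conditions: CH2=CHMgBr (4 equiv), THF, −20 to 0 °C; inverse quench into cold aq citric acid
Reagents that add atoms: vinylmagnesium bromide, C=C[Mg]Br
Why: Grignard addition to a Weinreb amide; the magnesium chelate of the tetrahedral intermediate prevents over-addition, the first equivalent only deprotonates the hydroxyl, and the cold acidic inverse quench keeps the released amine from adding to the enone.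

Step 12
Reactants: 17 (4R,5S)-4-[(benzyloxy)methyl]-5-hydroxy-5-(ArSi)pent-1-en-3-one
Product: 18 (1S,2S,3R)-2-[(benzyloxy)methyl]-1-(ArSi)pent-4-ene-1,3-diol (1,2-anti, 1,3-anti)
Conditions: Me4NBH(OAc)3, MeCN/AcOH (1:1), −30 °C
Reagents that add atoms: none
Why: Hydroxyl-directed 1,3-anti reduction (Evans–Saksena reduction); the benzylic hydroxyl exchanges onto boron and hydride is delivered within a chair transition state, setting the new carbinol (3R) anti to it, and triacetoxyborohydride reduces the enone carbonyl without conjugate reduction.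

Step 13
Reactants: 18 (1S,2S,3R)-2-[(benzyloxy)methyl]-1-(ArSi)pent-4-ene-1,3-diol
Product: 19 (2R,3S,4S,5S)-4-[(benzyloxy)methyl]-2-(iodomethyl)-5-(ArSi)oxolan-3-ol
Conditions: I2 (3 equiv), NaHCO3 (3 equiv), Et2O/H2O, 0 °C, dark; Na2S2O3 work-up
Reagents that add atoms: iodine, II
Why: Iodine reversibly forms an iodonium ion on the terminal alkene, the benzylic hydroxyl opens it at the internal carbon anti to iodine, and bicarbonate removes the proton so the closure is irreversible and kinetically controlled. The closest known reaction type is the iodoetherification of 4-pentene-1,3-diols to cis-2-(iodomethyl)-3-hydroxytetrahydrofurans, the ether counterpart of the kinetic iodolactonisation of 3-hydroxy-4-pentenoic acids. The one ring closes in the 5-exo-trig mode, forming O1–C2; the 6-endo mode would put positive charge on the primary carbon, and the C3 hydroxyl could only close three- or four-membered rings. The new stereocentre C2 is controlled by the free allylic C3 hydroxyl: the alkene reacts through the conformer in which the C3–O bond lies in the alkene plane, and closure from that conformer places the iodomethyl group cis to the hydroxyl. The substituents reinforce this, since the C5 aryl and C4 benzyloxymethyl groups can both sit pseudo-equatorial in the envelope that leads to the 2,5-cis product, which is the same isomer. The step needs facial selectivity (2,3-cis) and chemoselectivity between the hydroxyl and the benzyl ether oxygen, both of which could close five-membered rings; the hydroxyl should win because it loses a proton at once, whereas the ether must lose a benzyl group. The arenes are fully etherified and are not expected to be iodinated by iodine and bicarbonate without a Lewis acid or silver salt.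

Step 14
Reactants: 20 4-iodo-2-methoxyphenol
Product: 21 1-(benzyloxy)-4-iodo-2-methoxybenzene
Conditions: BnBr, K2CO3, DMF, rt
Reagents that add atoms: benzyl bromide, BrCc1ccccc1
Why: Williamson ether synthesis on a phenol.

Step 15
Reactants: 19 (2R,3S,4S,5S)-4-[(benzyloxy)methyl]-2-(iodomethyl)-5-(ArSi)oxolan-3-ol; 21 1-(benzyloxy)-4-iodo-2-methoxybenzene
Product: 22 (2S,3S,4S,5S)-2-{[4-(benzyloxy)-3-methoxyphenyl]methyl}-4-[(benzyloxy)methyl]-5-(ArSi)oxolan-3-ol
Conditions: 21 (1.5 equiv), NiI2·xH2O (10 mol%), 4,4′-di-tert-butyl-2,2′-bipyridine (10 mol%), pyridine (10 mol%), Mn powder (2 equiv), DMPU, 60 °C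
Reagents that add atoms: none
Why: Nickel-catalysed reductive cross-electrophile coupling of a primary alkyl iodide with an aryl iodide; the aryl iodide adds to zerovalent nickel, the alkyl iodide is converted to a primary radical that is captured at nickel, and reductive elimination forms the CH2–aryl bond. No long-lived alkylmetal forms, so O1 is not expelled, the free hydroxyl is tolerated, and no stereocentre is touched.

Step 16
Reactants: 22 (2S,3S,4S,5S)-2-{[4-(benzyloxy)-3-methoxyphenyl]methyl}-4-[(benzyloxy)methyl]-5-(ArSi)oxolan-3-ol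
Product: 23 (2S,3S,4S,5S)-2-{[4-(benzyloxy)-3-methoxyphenyl]methyl}-4-[(benzyloxy)methyl]-5-(ArOH)oxolan-3-ol
Conditions: TBAF, AcOH, THF, rt
Reagents that add atoms: none
Why: Fluoride cleavage of the silyl ether; acetic acid keeps the medium near neutral, and the phenols are still benzylated, so no phenoxide can open the dihydrobenzofuran.

Step 17
Reactants: 23 (2S,3S,4S,5S)-2-{[4-(benzyloxy)-3-methoxyphenyl]methyl}-4-[(benzyloxy)methyl]-5-(ArOH)oxolan-3-ol
Product: 24 (2S,3S,4S,5S)-2-[(4-hydroxy-3-methoxyphenyl)methyl]-4-(hydroxymethyl)-5-[(2R,3R)-2-(4-hydroxy-3-methoxyphenyl)-3-(hydroxymethyl)-7-methoxy-2,3-dihydro-1-benzofuran-5-yl]oxolan-3-ol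
Conditions: H2 (1 atm), 10% Pd/C, EtOAc/MeOH, rt; stopped when the alkyl benzyl ether is consumed
Reagents that add atoms: none
Why: Hydrogenolysis of two aryl benzyl ethers and one alkyl benzyl ether over palladium on carbon; the phenols are released without acid or base, so neither benzylic ether is ionised and the cis-dihydrobenzofuran is not exposed to quinone methide formation.

## Compound list

1 | methyl 3-bromo-4-hydroxy-5-methoxybenzoate | COC(=O)c1cc(Br)c(O)c(OC)c1 | starting material
2 | [4-(benzyloxy)-3-methoxyphenyl]methanol | OCc1ccc(OCc2ccccc2)c(OC)c1 | starting material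
3 | methyl 4-{[4-(benzyloxy)-3-methoxyphenyl]methoxy}-3-bromo-5-methoxybenzoate | COC(=O)c1cc(Br)c(OCc2ccc(OCc3ccccc3)c(OC)c2)c(OC)c1 | intermediate
4 | methyl 4-{[4-(benzyloxy)-3-methoxyphenyl]methoxy}-3-methoxy-5-(2-methoxy-2-oxoethyl)benzoate | COC(=O)Cc1cc(C(=O)OC)cc(OC)c1OCc1ccc(OCc2ccccc2)c(OC)c1 | intermediate
5 | methyl 4-{[4-(benzyloxy)-3-methoxyphenyl]methoxy}-3-(1-diazo-2-methoxy-2-oxoethyl)-5-methoxybenzoate | COC(=O)C(=[N+]=[N-])c1cc(C(=O)OC)cc(OC)c1OCc1ccc(OCc2ccccc2)c(OC)c1 | intermediate
6 | dimethyl (2R,3S)-2-[4-(benzyloxy)-3-methoxyphenyl]-7-methoxy-2,3-dihydro-1-benzofuran-3,5-dicarboxylate (2,3-cis) | COC(=O)c1cc(OC)c2c(c1)[C@H](C(=O)OC)[C@H](c1ccc(OCc3ccccc3)c(OC)c1)O2 | intermediate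
7 | {(2R,3R)-2-[4-(benzyloxy)-3-methoxyphenyl]-7-methoxy-2,3-dihydro-1-benzofuran-3,5-diyl}dimethanol (2,3-cis) | OCc1cc(OC)c2c(c1)[C@H](CO)[C@H](c1ccc(OCc3ccccc3)c(OC)c1)O2 | intermediate
8 | (2R,3R)-2-[4-(benzyloxy)-3-methoxyphenyl]-3-(hydroxymethyl)-7-methoxy-2,3-dihydro-1-benzofuran-5-carbaldehyde (2,3-cis) | O=Cc1cc(OC)c2c(c1)[C@H](CO)[C@H](c1ccc(OCc3ccccc3)c(OC)c1)O2 | intermediate
9 | (2R,3R)-2-[4-(benzyloxy)-3-methoxyphenyl]-3-{[(tert-butyldiphenylsilyl)oxy]methyl}-7-methoxy-2,3-dihydro-1-benzofuran-5-carbaldehyde (2,3-cis) | O=Cc1cc(OC)c2c(c1)[C@H](CO[Si](c3ccccc3)(c3ccccc3)C(C)(C)C)[C@H](c1ccc(OCc3ccccc3)c(OC)c1)O2 | intermediate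
10 | 3-(benzyloxy)propanoic acid | OC(=O)CCOCc1ccccc1 | starting material
11 | (4S)-4-benzyl-1,3-oxazolidin-2-one | O=C1OC[C@H](Cc2ccccc2)N1 | starting material
12 | 3-(benzyloxy)propanoic pivalic anhydride | CC(C)(C)C(=O)OC(=O)CCOCc1ccccc1 | intermediate
13 | (4S)-4-benzyl-3-[3-(benzyloxy)propanoyl]-1,3-oxazolidin-2-one | O=C(CCOCc1ccccc1)N1[C@@H](Cc2ccccc2)COC1=O | intermediate
14 | (4S)-4-benzyl-3-[(2R,3S)-2-[(benzyloxy)methyl]-3-(ArSi)-3-[(trimethylsilyl)oxy]propanoyl]-1,3-oxazolidin-2-one | C[Si](C)(C)O[C@H](c1cc(OC)c2c(c1)[C@H](CO[Si](c3ccccc3)(c3ccccc3)C(C)(C)C)[C@H](c1ccc(OCc3ccccc3)c(OC)c1)O2)[C@@H](COCc1ccccc1)C(=O)N1[C@@H](Cc2ccccc2)COC1=O | intermediate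
15 | (4S)-4-benzyl-3-[(2R,3S)-2-[(benzyloxy)methyl]-3-hydroxy-3-(ArSi)propanoyl]-1,3-oxazolidin-2-one (anti) | O[C@H](c1cc(OC)c2c(c1)[C@H](CO[Si](c3ccccc3)(c3ccccc3)C(C)(C)C)[C@H](c1ccc(OCc3ccccc3)c(OC)c1)O2)[C@@H](COCc1ccccc1)C(=O)N1[C@@H](Cc2ccccc2)COC1=O | intermediate
16 | (2R,3S)-2-[(benzyloxy)methyl]-3-hydroxy-N-methoxy-N-methyl-3-(ArSi)propanamide | O[C@H](c1cc(OC)c2c(c1)[C@H](CO[Si](c3ccccc3)(c3ccccc3)C(C)(C)C)[C@H](c1ccc(OCc3ccccc3)c(OC)c1)O2)[C@@H](COCc1ccccc1)C(=O)N(C)OC | intermediate
17 | (4R,5S)-4-[(benzyloxy)methyl]-5-hydroxy-5-(ArSi)pent-1-en-3-one | O[C@H](c1cc(OC)c2c(c1)[C@H](CO[Si](c3ccccc3)(c3ccccc3)C(C)(C)C)[C@H](c1ccc(OCc3ccccc3)c(OC)c1)O2)[C@@H](COCc1ccccc1)C(=O)C=C | intermediate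
18 | (1S,2S,3R)-2-[(benzyloxy)methyl]-1-(ArSi)pent-4-ene-1,3-diol (1,2-anti, 1,3-anti) | O[C@H](c1cc(OC)c2c(c1)[C@H](CO[Si](c3ccccc3)(c3ccccc3)C(C)(C)C)[C@H](c1ccc(OCc3ccccc3)c(OC)c1)O2)[C@@H](COCc1ccccc1)[C@H](O)C=C | intermediate
19 | (2R,3S,4S,5S)-4-[(benzyloxy)methyl]-2-(iodomethyl)-5-(ArSi)oxolan-3-ol (2,3-cis, 3,4-trans, 4,5-trans) | IC[C@@H]1O[C@H](c2cc(OC)c3c(c2)[C@H](CO[Si](c4ccccc4)(c4ccccc4)C(C)(C)C)[C@H](c2ccc(OCc4ccccc4)c(OC)c2)O3)[C@@H](COCc2ccccc2)[C@@H]1O | intermediate
20 | 4-iodo-2-methoxyphenol | COc1cc(I)ccc1O | starting material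
21 | 1-(benzyloxy)-4-iodo-2-methoxybenzene | COc1cc(I)ccc1OCc1ccccc1 | intermediate
22 | (2S,3S,4S,5S)-2-{[4-(benzyloxy)-3-methoxyphenyl]methyl}-4-[(benzyloxy)methyl]-5-(ArSi)oxolan-3-ol | COc1cc(C[C@@H]2O[C@H](c3cc(OC)c4c(c3)[C@H](CO[Si](c5ccccc5)(c5ccccc5)C(C)(C)C)[C@H](c3ccc(OCc5ccccc5)c(OC)c3)O4)[C@@H](COCc3ccccc3)[C@@H]2O)ccc1OCc1ccccc1 | intermediate
23 | (2S,3S,4S,5S)-2-{[4-(benzyloxy)-3-methoxyphenyl]methyl}-4-[(benzyloxy)methyl]-5-(ArOH)oxolan-3-ol | COc1cc(C[C@@H]2O[C@H](c3cc(OC)c4c(c3)[C@H](CO)[C@H](c3ccc(OCc5ccccc5)c(OC)c3)O4)[C@@H](COCc3ccccc3)[C@@H]2O)ccc1OCc1ccccc1 | intermediate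
24 | (2S,3S,4S,5S)-2-[(4-hydroxy-3-methoxyphenyl)methyl]-4-(hydroxymethyl)-5-[(2R,3R)-2-(4-hydroxy-3-methoxyphenyl)-3-(hydroxymethyl)-7-methoxy-2,3-dihydro-1-benzofuran-5-yl]oxolan-3-ol | COc1cc(C[C@@H]2O[C@H](c3cc(OC)c4c(c3)[C@H](CO)[C@H](c3ccc(O)c(OC)c3)O4)[C@@H](CO)[C@@H]2O)ccc1O | target

## Step count and least certain steps

Total step count: 17. Longest linear sequence: 15 steps (1 to 24 through steps 1–7, 9–13 and 15–17). Steps 8 and 14 prepare side fragments.

**Step 13 (key step).**
- What may go wrong: poor facial selectivity at C2 if the directing effect of the allylic hydroxyl is weakened by the neighbouring branch; or competing closure through the benzyl ether oxygen with loss of the benzyl group, which is also a five-membered closure.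
- Fallback, from 18 back to 19: C2 would be set by reagent control and an invertive substitution.
  - Titanium tartrate epoxidation of the allylic alcohol of 18 (Ti(OiPr)4, L-(+)-diisopropyl tartrate chosen as the matched ligand by the usual mnemonic, t-BuOOH, 4 Å molecular sieves, CH2Cl2, −20 °C) should give the erythro epoxy diol (1S,2R,3S)-2-[(benzyloxy)methyl]-1-(ArSi)-3-[(2R)-oxiran-2-yl]propane-1,3-diol F1.
  - Catalytic camphorsulfonic acid in CH2Cl2 at 0 °C would let the benzylic hydroxyl open the epoxide at its internal carbon with inversion, a 5-exo closure, giving (2S,3S,4S,5S)-4-[(benzyloxy)methyl]-2-(hydroxymethyl)-5-(ArSi)oxolan-3-ol F2.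
  - Selective iodination of the primary hydroxyl (I2, PPh3, imidazole, THF, 0 °C) returns to 19.

**Step 15.**
- What may go wrong: reductive ring opening, if the iodide-bearing carbon is transferred to a metal (direct insertion of manganese, or an alkylnickel that lives too long) and O1 is then eliminated; or homocoupling of the alkyl iodide, which is more reactive than the electron-rich aryl iodide.
- Fallback, from 19 back to 23: a cross-coupling with a preformed aryl nucleophile and no metal reductant.
  - Silylation of 19 (TESCl, imidazole, CH2Cl2) gives (2R,3S,4R,5S)-4-[(benzyloxy)methyl]-2-(iodomethyl)-5-(ArSi)-3-[(triethylsilyl)oxy]oxolane F3.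
  - Iodine–magnesium exchange on 21 (i-PrMgCl·LiCl, THF, −20 °C) gives [4-(benzyloxy)-3-methoxyphenyl]magnesium chloride F4.
  - Slow addition of F4 to F3 with FeCl3 (5 mol%) and TMEDA in THF at 0 °C (iron-catalysed Kumada-type coupling of a primary alkyl iodide) should give the triethylsilyl ether of 22, (2S,3S,4R,5S)-2-{[4-(benzyloxy)-3-methoxyphenyl]methyl}-4-[(benzyloxy)methyl]-5-(ArSi)-3-[(triethylsilyl)oxy]oxolane F5.
  - TBAF/AcOH in THF removes both silyl groups and returns to 23.

**Step 4.**
- What may go wrong: erosion of enantioselectivity, because the flanking methoxy group twists the benzyloxy group out of the arene plane and changes the insertion geometry compared with known substrates; or partial epimerisation of the cis ester on handling.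
- Fallback, from 8 back to 8: enzymatic enrichment.
  - Lipase-catalysed acylation of the primary alcohol of scalemic 8 (Burkholderia cepacia lipase, vinyl acetate, t-BuOMe, rt) is run to the conversion that leaves one enantiomer behind.
  - If the (2R,3R) enantiomer reacts faster, it is collected as [(2R,3R)-2-[4-(benzyloxy)-3-methoxyphenyl]-5-formyl-7-methoxy-2,3-dihydro-1-benzofuran-3-yl]methyl acetate F6 and returned to 8 by K2CO3 in MeOH at 0 °C.
  - If it reacts slower, enriched 8 is the recovered alcohol.

**Step 9.**
- What may go wrong: elimination of benzyloxide from the magnesium enolate at room temperature, giving the acryloyl imide; or low conversion with the hindered, electron-rich aldehyde.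
- Fallback, from 13 and 9 back to 15: a preformed boron enolate at low temperature with an open transition state.
  - Imide 13 with Bu2BOTf and i-Pr2NEt in CH2Cl2 at −78 °C gives the dibutylboron Z-enolate of 13, F7.
  - F7 is added to aldehyde 9 precomplexed with Et2AlCl at −78 °C. This Lewis acid-promoted anti-aldol attacks the same enolate face and should give 15 directly.

**Step 17.**
- What may go wrong: over-reduction, that is hydrogenolytic cleavage of the benzylic C5–O1 or C2′–O1′ bond while the slower alkyl benzyl ether is still being removed.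
- Fallback, from 23 back to 24: non-reductive debenzylation with BCl3 and pentamethylbenzene as cation scavenger in CH2Cl2 at −78 °C, quenched cold with MeOH. It makes no new isolated compound.

## Further compounds

F1 | step 13 | (1S,2R,3S)-2-[(benzyloxy)methyl]-1-(ArSi)-3-[(2R)-oxiran-2-yl]propane-1,3-diol | O[C@H](c1cc(OC)c2c(c1)[C@H](CO[Si](c3ccccc3)(c3ccccc3)C(C)(C)C)[C@H](c1ccc(OCc3ccccc3)c(OC)c1)O2)[C@@H](COCc1ccccc1)[C@H](O)[C@H]1CO1
F2 | step 13 | (2S,3S,4S,5S)-4-[(benzyloxy)methyl]-2-(hydroxymethyl)-5-(ArSi)oxolan-3-ol | OC[C@@H]1O[C@H](c2cc(OC)c3c(c2)[C@H](CO[Si](c4ccccc4)(c4ccccc4)C(C)(C)C)[C@H](c2ccc(OCc4ccccc4)c(OC)c2)O3)[C@@H](COCc2ccccc2)[C@@H]1O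
F3 | step 15 | (2R,3S,4R,5S)-4-[(benzyloxy)methyl]-2-(iodomethyl)-5-(ArSi)-3-[(triethylsilyl)oxy]oxolane | IC[C@@H]1O[C@H](c2cc(OC)c3c(c2)[C@H](CO[Si](c4ccccc4)(c4ccccc4)C(C)(C)C)[C@H](c2ccc(OCc4ccccc4)c(OC)c2)O3)[C@@H](COCc2ccccc2)[C@@H]1O[Si](CC)(CC)CC
F4 | step 15 | [4-(benzyloxy)-3-methoxyphenyl]magnesium chloride | COc1cc([Mg]Cl)ccc1OCc1ccccc1
F5 | step 15 | (2S,3S,4R,5S)-2-{[4-(benzyloxy)-3-methoxyphenyl]methyl}-4-[(benzyloxy)methyl]-5-(ArSi)-3-[(triethylsilyl)oxy]oxolane | COc1cc(C[C@@H]2O[C@H](c3cc(OC)c4c(c3)[C@H](CO[Si](c5ccccc5)(c5ccccc5)C(C)(C)C)[C@H](c3ccc(OCc5ccccc5)c(OC)c3)O4)[C@@H](COCc3ccccc3)[C@@H]2O[Si](CC)(CC)CC)ccc1OCc1ccccc1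
F6 | step 4 | [(2R,3R)-2-[4-(benzyloxy)-3-methoxyphenyl]-5-formyl-7-methoxy-2,3-dihydro-1-benzofuran-3-yl]methyl acetate | O=Cc1cc(OC)c2c(c1)[C@H](COC(C)=O)[C@H](c1ccc(OCc3ccccc3)c(OC)c1)O2
F7 | step 9 | dibutylboron Z-enolate of (4S)-4-benzyl-3-[3-(benzyloxy)propanoyl]-1,3-oxazolidin-2-one | CCCCB(CCCC)O/C(=C\COCc1ccccc1)N1[C@@H](Cc2ccccc2)COC1=O
F0 | step 17 | none | none
A1 | alternative 1 | cis-4-[4-(benzyloxy)-3-methoxybenzyl]-2,2-dichloro-3-[(R)-1-(2,4,6-triisopropylphenyl)ethoxy]cyclobutan-1-one | O=C1C(Cl)(Cl)[C@H](O[C@H](C)c2c(C(C)C)cc(C(C)C)cc2C(C)C)[C@@H]1Cc1ccc(OCc2ccccc2)c(OC)c1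
A2 | alternative 1 | 1-(benzyloxy)-2-methoxy-4-{(Z)-3-[(R)-1-(2,4,6-triisopropylphenyl)ethoxy]prop-2-en-1-yl}benzene | COc1cc(C/C=C\O[C@H](C)c2c(C(C)C)cc(C(C)C)cc2C(C)C)ccc1OCc1ccccc1
A3 | alternative 1 | dichloroketene | ClC(Cl)=C=O
A4 | alternative 2 | cis-5-bromo-3-{[(tert-butyldimethylsilyl)oxy]methyl}-7-methoxy-2-(3-methoxy-4-tosyloxyphenyl)-2,3-dihydrobenzofuran | Brc1cc(OC)c2c(c1)[C@H](CO[Si](C)(C)C(C)(C)C)[C@H](c1ccc(OS(=O)(=O)c3ccc(C)cc3)c(OC)c1)O2
A5 | alternative 2 | syn-2-(5-bromo-2-hydroxy-3-methoxyphenyl)-3-[(tert-butyldimethylsilyl)oxy]-1-(3-methoxy-4-tosyloxyphenyl)propan-1-ol | Brc1cc(OC)c(O)c(c1)[C@H](CO[Si](C)(C)C(C)(C)C)[C@H](O)c1ccc(OS(=O)(=O)c2ccc(C)cc2)c(OC)c1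
A6 | alternative 3 | 2,5-cis-2-(4-benzyloxy-3-methoxybenzyl)-5-[cis-2-(4-benzyloxy-3-methoxyphenyl)-3-(benzyloxymethyl)-7-methoxy-2,3-dihydrobenzofuran-5-yl]tetrahydrofuran-3-one | COc1cc(C[C@@H]2O[C@H](c3cc(OC)c4c(c3)[C@H](COCc3ccccc3)[C@H](c3ccc(OCc5ccccc5)c(OC)c3)O4)CC2=O)ccc1OCc1ccccc1
A7 | alternative 3 | 2,5-cis-5-(4-benzyloxy-3-methoxybenzyl)-2-[cis-2-(4-benzyloxy-3-methoxyphenyl)-3-(benzyloxymethyl)-7-methoxy-2,3-dihydrobenzofuran-5-yl]-4-methylene-1,3-dioxolane | C=C1O[C@@H](c2cc(OC)c3c(c2)[C@H](COCc2ccccc2)[C@H](c2ccc(OCc4ccccc4)c(OC)c2)O3)O[C@H]1Cc1ccc(OCc2ccccc2)c(OC)c1
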